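Ring A of the target holds a quaternary C10 that lies para to the C3 oxygen and is bonded to C9 of ring B, so ring A can be carried as a silyl-protected phenol whose methyl-bearing para carbon is attacked by C9.
Retrosynthetic cuts, in this order: the ester C–O bonds at C3 and C4; the C7=C11 alkene (back to a C11 carbinol); C4–O and C5–H (back to the C4=C5 enone); C9–C10 (anodic closure of ring B onto the arene); C6–C7 (benzylation of a chiral imide dienolate).
Forward: the ring A benzylic bromide is joined to a five-carbon acyl unit, the chain is turned into a silyl enol ether, ring B closes by C9–C10 coupling with dearomatisation of ring A, then ring A is reduced, oxygenated and esterified.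
Stereochemistry: C7 from the (R)-oxazolidinone alkylation; C10 from C7 in the ring closure; C5 from dissolving-metal reduction; C4 from α-face Rubottom oxidation; C3 from hydroxyl-directed hydride delivery; the ester stereocentre from (R)-2-methylbutanoic acid.

Key step: step 12

Remark: eudesmane numbering is used for the bicyclic compounds (ring A = C1–C5 and C10, ring B = C5–C10, C11 = side-chain carbon on C7), α/β refer to the usual drawing with the C10 methyl β (all bicyclic compounds have this 10β-methyl and, while C7 is sp3, a 7β side chain), Ar stands for 2,6-dimethyl-3-(triisopropylsilyloxy)phenyl, and the C8 carbinol of 21–25 is assumed to be the equatorial 8α epimer, which is without consequence because C8 returns to a ketone in step 16.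

Step 1
Reactants: 1 2,6-dimethylbenzaldehyde
Product: 2 3-bromo-2,6-dimethylbenzaldehyde
Conditions: N-bromosuccinimide (1.05 equiv), conc. H2SO4, rt
Reagents that add atoms: N-bromosuccinimide, O=C1CCC(=O)N1Br
Why: Electrophilic aromatic bromination in strong acid should go to C3 alone, because this position is ortho/para to both methyl groups and meta to the formyl group, and one equivalent of reagent should stop at the monobromide.

Step 2
Reactants: 2 3-bromo-2,6-dimethylbenzaldehyde
Product: 4 3-hydroxy-2,6-dimethylbenzaldehyde, via pinacol boronate 3 (not isolated)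
Conditions: B2pin2, PdCl2(dppf) (3 mol %), KOAc, dioxane, 90 °C; then NaBO3·4H2O, THF/H2O, rt
Reagents that add atoms: sodium perborate, [Na+].[O-]OB=O
Why: Miyaura borylation of the aryl bromide followed by perborate oxidation of the C–B bond (aryl shift from boron to peroxide oxygen) converts Ar–Br into Ar–OH under conditions that a hindered, non-enolisable aldehyde tolerates.

Step 3
Reactants: 4 3-hydroxy-2,6-dimethylbenzaldehyde
Product: 5 2,6-dimethyl-3-(triisopropylsilyloxy)benzaldehyde
Conditions: i-Pr3SiCl, imidazole, DMF, rt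
Reagents that add atoms: chlorotri(propan-2-yl)silane, CC(C)[Si](Cl)(C(C)C)C(C)C
Why: Imidazole-promoted silylation of the phenol gives a bulky aryl silyl ether that withstands every base and nucleophile up to step 12 and later crowds C4.

Step 4
Reactants: 5 2,6-dimethyl-3-(triisopropylsilyloxy)benzaldehyde
Product: 6 [2,6-dimethyl-3-(triisopropylsilyloxy)phenyl]methanol
Conditions: NaBH4, MeOH/THF, 0 °C
Reagents that add atoms: none
Why: Borohydride reduction of an aromatic aldehyde gives the benzylic alcohol and leaves the aryl silyl ether intact.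

Step 5
Reactants: 6 [2,6-dimethyl-3-(triisopropylsilyloxy)phenyl]methanol
Product: 7 2,6-dimethyl-3-(triisopropylsilyloxy)benzyl bromide
Conditions: CBr4, PPh3, CH2Cl2, 0 °C
Reagents that add atoms: tetrabromomethane, BrC(Br)(Br)Br
Why: The Appel reaction turns the primary benzylic alcohol into the bromide under neutral conditions that do not cleave the silyl ether.

Step 6
Reactants: 8 (4R)-4-benzyl-1,3-oxazolidin-2-one; 9 3-methylbut-2-enoyl chloride
Product: 11 (4R)-4-benzyl-3-(3-methylbut-2-enoyl)-1,3-oxazolidin-2-one, via lithium oxazolidinide 10 (not isolated)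
Conditions: n-BuLi, THF, −78 °C; then 9, −78 → 0 °C
Reagents that add atoms: none
Why: N-Acylation of the lithiated oxazolidinone with an acid chloride at low temperature is the standard entry to N-enoyl imides and avoids deconjugation of the acyl group.

Step 7
Reactants: 11 (4R)-4-benzyl-3-(3-methylbut-2-enoyl)-1,3-oxazolidin-2-one; 7 2,6-dimethyl-3-(triisopropylsilyloxy)benzyl bromide
Product: 13 (4R)-4-benzyl-3-[(2R)-2-(ArCH2)-3-methylbut-3-enoyl]-1,3-oxazolidin-2-one, via sodium dienolate 12 (not isolated)
Conditions: NaN(SiMe3)2 (1.1 equiv), THF, −78 °C; then 7, −78 → −20 °C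
Reagents that add atoms: none
Why: In this auxiliary-controlled (Evans) alkylation of an extended enolate, γ-deprotonation of the s-cis enoyl imide gives the chelated Z-dienolate, which takes up the benzylic bromide at the α-carbon on the face opposite the C4 benzyl group, so that C7 is set (2R in the acyl chain) and the isopropenyl group is left out of conjugation.

Step 8
Reactants: 13 (4R)-4-benzyl-3-[(2R)-2-(ArCH2)-3-methylbut-3-enoyl]-1,3-oxazolidin-2-one
Product: 14 (4R)-4-benzyl-3-[(2R)-2-(ArCH2)-3-hydroxy-3-methylbutanoyl]-1,3-oxazolidin-2-one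
Conditions: Co(acac)2 (20 mol %), PhSiH3, O2 (1 atm), THF, rt
Reagents that add atoms: dioxygen, O=O
Why: Mukaiyama hydration (cobalt-mediated hydrogen-atom transfer to the terminal carbon, capture of the tertiary radical by O2, reduction of the peroxide by the silane) adds water in the Markovnikov sense to the 1,1-disubstituted alkene without touching the C7 stereocentre and creates no new one.

Step 9
Reactants: 14 (4R)-4-benzyl-3-[(2R)-2-(ArCH2)-3-hydroxy-3-methylbutanoyl]-1,3-oxazolidin-2-one
Product: 15 (2R)-2-(ArCH2)-3-hydroxy-N-methoxy-N,3-dimethylbutanamide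
Conditions: MeNH(OMe)·HCl, AlMe3, CH2Cl2, −20 → 0 °C
Reagents that add atoms: N,O-dimethylhydroxylamine hydrochloride, CNOC.Cl
Why: Aluminium-amide transamination of a β-hydroxy imide gives the Weinreb amide because the aluminium alkoxide of the β-hydroxyl delivers the amide to the exocyclic carbonyl, and auxiliary 8 is released for reuse.

Step 10
Reactants: 15 (2R)-2-(ArCH2)-3-hydroxy-N-methoxy-N,3-dimethylbutanamide
Product: 16 (3R)-3-(ArCH2)-4-hydroxy-4-methylpentan-2-one
Conditions: MeMgBr (3 equiv), THF, 0 °C; aqueous NH4Cl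
Reagents that add atoms: methylmagnesium bromide, C[Mg]Br
Why: In the Weinreb ketone synthesis the chelated tetrahedral adduct resists a second addition, the tertiary hydroxyl is merely deprotonated, and C9 enters as the methyl group while C7 stays configurationally intact.

Step 11
Reactants: 16 (3R)-3-(ArCH2)-4-hydroxy-4-methylpentan-2-one
Product: 18 (3R)-3-(ArCH2)-4-methyl-2,4-bis(trimethylsilyloxy)pent-1-ene, via dilithium alkoxide enolate 17 (not isolated)
Conditions: LiN(i-Pr)2 (2.5 equiv), THF, −78 °C; then Me3SiCl (4 equiv), Et3N, −78 → 0 °C; non-aqueous work-up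
Reagents that add atoms: chlorotrimethylsilane, C[Si](C)(C)Cl
Why: Kinetic enolisation with the lithium amide removes a proton from the open C9 methyl group and not from the shielded C7 methine, the lithium aldolate does not fragment at −78 °C, and O-silylation of enolate and tertiary alkoxide gives the terminal silyl enol ether (kinetic silyl enol ether formation).

Step 12
Reactants: 18 (3R)-3-(ArCH2)-4-methyl-2,4-bis(trimethylsilyloxy)pent-1-ene
Product: 19 (7R,10S)-11-(trimethylsilyloxy)eudesma-1,4-diene-3,8-dione
Conditions: undivided cell, reticulated vitreous carbon anode, Pt cathode, constant current (about 2.2 F/mol), LiClO4 (0.1 M), 2,6-lutidine, MeCN/i-PrOH (4:1), rt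
Reagents that add atoms: none
Why: One-electron oxidation at the anode of the silyl enol ether (or of the electron-rich aryl silyl ether, which is close in potential) gives a radical cation in which C9 bonds to C10, and loss of a second electron with transfer of the trimethylsilyl group from the C8 oxygen and the triisopropylsilyl group from the C3 oxygen to the alcohol co-solvent leaves the C8 ketone and the ring A dienone, since C10 carries a methyl group and cannot rearomatise. The closest known reaction types are the anodic coupling of silyl enol ethers with tethered electron-rich arenes in LiClO4/2,6-lutidine media and the anodic conversion of para-substituted phenols and their ethers into 4,4-disubstituted cyclohexa-2,5-dienones by capture of a tethered π-nucleophile. Ring B closes in a six-membered mode onto the arene carbon ortho to the tether, 6-exo with respect to the arene bond C10=C1 and 6-endo with respect to the enol ether. C10 is the only new stereocentre and is controlled by C7: in a chair-like closure the bulky 2-silyloxypropan-2-yl group is equatorial, so C9 adds to the arene face that leaves the C10 methyl cis to the C7 side chain (7R gives 10S). The step needs bonding at C10 (para to oxygen) and not at C4 (ortho), which the larger coefficient para to oxygen, the triisopropylsilyl ether crowding C4 and the greater stability of the cross-conjugated dienone should secure, and it needs ring closure to outrun benzylic deprotonation of the oxidised arene, which the intramolecular six-membered closure by a strongly nucleophilic enol ether should provide.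

Step 13
Reactants: 19 (7R,10S)-11-(trimethylsilyloxy)eudesma-1,4-diene-3,8-dione
Product: 20 (7R,10R)-11-(trimethylsilyloxy)eudesm-4-ene-3,8-dione
Conditions: H2 (1 atm), RhCl(PPh3)3 (10 mol %), benzene/EtOH (1:1), rt
Reagents that add atoms: none
Why: Homogeneous hydrogenation with the rhodium phosphine complex saturates the disubstituted C1=C2 bond of a cross-conjugated dienone and leaves the tetrasubstituted C4=C5 bond and both ketones alone, as is usual for 1,4-dien-3-ones.

Step 14
Reactants: 20 (7R,10R)-11-(trimethylsilyloxy)eudesm-4-ene-3,8-dione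
Product: 22 3,8α,11-tris(trimethylsilyloxy)-5αH-eudesm-3-ene, via dilithium enolate alkoxide 21 (not isolated)
Conditions: Li (4.4 equiv), NH3/THF, t-BuOH (2.0 equiv), −78 °C; NH3 removed; then Me3SiCl, Et3N, THF, −78 → 0 °C
Reagents that add atoms: chlorotrimethylsilane, C[Si](C)(C)Cl
Why: Dissolving-metal (Birch-type) reduction of the enone gives the trans-fused lithium enolate by axial protonation of C5 anti to the angular methyl group (5α-H), the C8 ketone is reduced in the same flask to the equatorial alkoxide, and silylation traps the enolate regiospecifically as the C3=C4 silyl enol ether (reductive enolate trapping).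

Step 15
Reactants: 22 3,8α,11-tris(trimethylsilyloxy)-5αH-eudesm-3-ene
Product: 25 4α,8α,11-trihydroxy-5αH-eudesman-3-one, via silyloxy epoxide 23 (not isolated), via silyloxy ketone 24 (not isolated)
Conditions: m-CPBA, NaHCO3, CH2Cl2, −20 → 0 °C; then 1 M HCl, THF, rt
Reagents that add atoms: 3-chloroperoxybenzoic acid, OOC(=O)c1cccc(Cl)c1
Why: In this Rubottom oxidation the peracid epoxidises the silyl enol ether from the α face, away from the axial C10 methyl group, the epoxide opens with 1,4-silyl shift to the 4α-silyloxy ketone (4β-methyl), and dilute acid removes the three trimethylsilyl groups.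

Step 16
Reactants: 25 4α,8α,11-trihydroxy-5αH-eudesman-3-one
Product: 26 4α,11-dihydroxy-5αH-eudesmane-3,8-dione
Conditions: Dess–Martin periodinane, NaHCO3, CH2Cl2, rt
Reagents that add atoms: none
Why: Dess–Martin oxidation returns the only secondary alcohol to the C8 ketone, the two tertiary hydroxyls cannot be oxidised, and the buffered neutral medium should spare the new β-hydroxy ketone from retro-aldol cleavage.

Step 17
Reactants: 26 4α,11-dihydroxy-5αH-eudesmane-3,8-dione
Product: 27 4α-hydroxy-5αH-eudesm-7(11)-ene-3,8-dione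
Conditions: p-TsOH·H2O (10 mol %), benzene, 50 °C
Reagents that add atoms: none
Why: Acid-catalysed aldol dehydration of the tertiary β-hydroxy ketone gives the conjugated isopropylidene ketone (any isopropenyl isomer equilibrates to it under the same conditions), while the C4 hydroxyl next to the C3 carbonyl does not ionise and no stereocentre other than the now superfluous C7 is lost.

Step 18
Reactants: 27 4α-hydroxy-5αH-eudesm-7(11)-ene-3,8-dione
Product: 28 3β,4α-dihydroxy-5αH-eudesm-7(11)-en-8-one
Conditions: Me4NBH(OAc)3, AcOH/MeCN (1:1), −30 → 0 °C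
Reagents that add atoms: none
Why: In this hydroxyl-directed triacetoxyborohydride reduction the reagent binds the 4α-hydroxyl and delivers hydride to C3 from the α (axial) face, giving the equatorial 3β-alcohol trans to the C4 oxygen, while the conjugated C8 ketone, which has no directing hydroxyl, is not reduced.

Step 19
Reactants: 28 3β,4α-dihydroxy-5αH-eudesm-7(11)-en-8-one; 29 (2R)-2-methylbutanoic acid
Product: 30 4α-hydroxy-8-oxo-5αH-eudesm-7(11)-en-3β-yl (2R)-2-methylbutanoate
Conditions: DCC, DMAP (10 mol %), CH2Cl2, 0 °C → rt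
Reagents that add atoms: none
Why: Steglich esterification acylates the secondary 3β-hydroxyl and leaves the hindered tertiary 4α-hydroxyl free, and carbodiimide activation with catalytic DMAP at low temperature should not epimerise the α-stereocentre that the acid brings in.

Step 20
Reactants: 30 4α-hydroxy-8-oxo-5αH-eudesm-7(11)-en-3β-yl (2R)-2-methylbutanoate
Product: 31 (3S,4S,5R,10R)-4-acetoxy-8-oxoeudesm-7(11)-en-3-yl (2R)-2-methylbutanoate
Conditions: Ac2O, DMAP, Et3N, CH2Cl2, 40 °C
Reagents that add atoms: acetic anhydride, CC(=O)OC(C)=O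
Why: DMAP-catalysed acetylation with excess anhydride at slightly raised temperature esterifies the tertiary 4α-hydroxyl without touching a stereocentre, the secondary ester or the enone.

Compound list
1 | 2,6-dimethylbenzaldehyde | Cc1cccc(C)c1C=O | starting material
2 | 3-bromo-2,6-dimethylbenzaldehyde | Cc1ccc(Br)c(C)c1C=O | intermediate
3 | 2,6-dimethyl-3-(4,4,5,5-tetramethyl-1,3,2-dioxaborolan-2-yl)benzaldehyde | Cc1ccc(B2OC(C)(C)C(C)(C)O2)c(C)c1C=O | intermediate
4 | 3-hydroxy-2,6-dimethylbenzaldehyde | Cc1ccc(O)c(C)c1C=O | intermediate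
5 | 2,6-dimethyl-3-[tri(propan-2-yl)silyloxy]benzaldehyde | Cc1ccc(O[Si](C(C)C)(C(C)C)C(C)C)c(C)c1C=O | intermediate
6 | {2,6-dimethyl-3-[tri(propan-2-yl)silyloxy]phenyl}methanol | Cc1ccc(O[Si](C(C)C)(C(C)C)C(C)C)c(C)c1CO | intermediate
7 | [3-(bromomethyl)-2,4-dimethylphenoxy]tri(propan-2-yl)silane | Cc1ccc(O[Si](C(C)C)(C(C)C)C(C)C)c(C)c1CBr | intermediate
8 | (4R)-4-benzyl-1,3-oxazolidin-2-one | O=C1N[C@H](Cc2ccccc2)CO1 | starting material
9 | 3-methylbut-2-enoyl chloride | CC(C)=CC(=O)Cl | starting material
10 | lithium (4R)-4-benzyl-2-oxo-1,3-oxazolidin-3-ide | [Li]N1[C@H](Cc2ccccc2)COC1=O | intermediate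
11 | (4R)-4-benzyl-3-(3-methylbut-2-enoyl)-1,3-oxazolidin-2-one | CC(C)=CC(=O)N1[C@H](Cc2ccccc2)COC1=O | intermediate
12 | sodium (1Z)-1-[(4R)-4-benzyl-2-oxo-1,3-oxazolidin-3-yl]-3-methylbuta-1,3-dien-1-olate | C=C(C)/C=C(\O[Na])N1[C@H](Cc2ccccc2)COC1=O | intermediate
13 | (4R)-4-benzyl-3-[(2R)-2-({2,6-dimethyl-3-[tri(propan-2-yl)silyloxy]phenyl}methyl)-3-methylbut-3-enoyl]-1,3-oxazolidin-2-one | C=C(C)[C@@H](Cc1c(C)ccc(O[Si](C(C)C)(C(C)C)C(C)C)c1C)C(=O)N1[C@H](Cc2ccccc2)COC1=O | intermediate
14 | (4R)-4-benzyl-3-[(2R)-2-({2,6-dimethyl-3-[tri(propan-2-yl)silyloxy]phenyl}methyl)-3-hydroxy-3-methylbutanoyl]-1,3-oxazolidin-2-one | CC(C)(O)[C@@H](Cc1c(C)ccc(O[Si](C(C)C)(C(C)C)C(C)C)c1C)C(=O)N1[C@H](Cc2ccccc2)COC1=O | intermediate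
15 | (2R)-2-({2,6-dimethyl-3-[tri(propan-2-yl)silyloxy]phenyl}methyl)-3-hydroxy-N-methoxy-N,3-dimethylbutanamide | CC(C)(O)[C@@H](Cc1c(C)ccc(O[Si](C(C)C)(C(C)C)C(C)C)c1C)C(=O)N(C)OC | intermediate
16 | (3R)-3-({2,6-dimethyl-3-[tri(propan-2-yl)silyloxy]phenyl}methyl)-4-hydroxy-4-methylpentan-2-one | CC(C)(O)[C@@H](Cc1c(C)ccc(O[Si](C(C)C)(C(C)C)C(C)C)c1C)C(C)=O | intermediate
17 | dilithium (3R)-3-({2,6-dimethyl-3-[tri(propan-2-yl)silyloxy]phenyl}methyl)-4-methylpent-1-ene-2,4-diolate | [Li]OC(C)(C)[C@@H](Cc1c(C)ccc(O[Si](C(C)C)(C(C)C)C(C)C)c1C)C(=C)O[Li] | intermediate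
18 | (3R)-3-({2,6-dimethyl-3-[tri(propan-2-yl)silyloxy]phenyl}methyl)-4-methyl-2,4-bis(trimethylsilyloxy)pent-1-ene | C[Si](C)(C)OC(C)(C)[C@@H](Cc1c(C)ccc(O[Si](C(C)C)(C(C)C)C(C)C)c1C)C(=C)O[Si](C)(C)C | intermediate
19 | (7R,10S)-11-(trimethylsilyloxy)eudesma-1,4-diene-3,8-dione (10β-methyl, 7β side chain) | O=C1C=C[C@]2(C)CC(=O)[C@@H](C(C)(C)O[Si](C)(C)C)CC2=C1C | intermediate
20 | (7R,10R)-11-(trimethylsilyloxy)eudesm-4-ene-3,8-dione | O=C1CC[C@]2(C)CC(=O)[C@@H](C(C)(C)O[Si](C)(C)C)CC2=C1C | intermediate
21 | dilithium 11-(trimethylsilyloxy)-5αH-eudesm-3-ene-3,8α-diolate | [Li]OC=1CC[C@]2(C)C[C@H](O[Li])[C@@H](C(C)(C)O[Si](C)(C)C)C[C@H]2C=1C | intermediate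
22 | 3,8α,11-tris(trimethylsilyloxy)-5αH-eudesm-3-ene | C[Si](C)(C)OC=1CC[C@]2(C)C[C@H](O[Si](C)(C)C)[C@@H](C(C)(C)O[Si](C)(C)C)C[C@H]2C=1C | intermediate
23 | 3α,4α-epoxy-3β,8α,11-tris(trimethylsilyloxy)-5αH-eudesmane | C[Si](C)(C)O[C@@]12CC[C@]3(C)C[C@H](O[Si](C)(C)C)[C@@H](C(C)(C)O[Si](C)(C)C)C[C@H]3[C@]1(C)O2 | intermediate
24 | 4α,8α,11-tris(trimethylsilyloxy)-5αH-eudesman-3-one | O=C1CC[C@]2(C)C[C@H](O[Si](C)(C)C)[C@@H](C(C)(C)O[Si](C)(C)C)C[C@H]2[C@]1(C)O[Si](C)(C)C | intermediate
25 | 4α,8α,11-trihydroxy-5αH-eudesman-3-one | O=C1CC[C@]2(C)C[C@H](O)[C@@H](C(C)(C)O)C[C@H]2[C@]1(C)O | intermediate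
26 | 4α,11-dihydroxy-5αH-eudesmane-3,8-dione | O=C1CC[C@]2(C)CC(=O)[C@@H](C(C)(C)O)C[C@H]2[C@]1(C)O | intermediate
27 | 4α-hydroxy-5αH-eudesm-7(11)-ene-3,8-dione | O=C1CC[C@]2(C)CC(=O)C(=C(C)C)C[C@H]2[C@]1(C)O | intermediate
28 | 3β,4α-dihydroxy-5αH-eudesm-7(11)-en-8-one | O[C@H]1CC[C@]2(C)CC(=O)C(=C(C)C)C[C@H]2[C@]1(C)O | intermediate
29 | (2R)-2-methylbutanoic acid | CC[C@@H](C)C(=O)O | starting material
30 | 4α-hydroxy-8-oxo-5αH-eudesm-7(11)-en-3β-yl (2R)-2-methylbutanoate | CC[C@@H](C)C(=O)O[C@H]1CC[C@]2(C)CC(=O)C(=C(C)C)C[C@H]2[C@]1(C)O | intermediate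
31 | (3S,4S,5R,10R)-4-acetoxy-8-oxoeudesm-7(11)-en-3-yl (2R)-2-methylbutanoate (3β-acyloxy, 4α-acetoxy, 5αH, 10β-methyl) | CC[C@@H](C)C(=O)O[C@H]1CC[C@]2(C)CC(=O)C(=C(C)C)C[C@H]2[C@]1(C)OC(C)=O | target

Total step count: 20. Longest linear sequence: 19 steps (steps 1–5 and 7–20, counted from 1); step 6 is a one-step branch.

The three steps most likely to fail, riskiest first:

Step 12. The oxidised substrate may be diverted before C9 reaches C10. Possible diversions are loss of a benzylic proton from the C10 or C4 methyl group of the oxidised arene, loss of the C7 proton next to the oxidised enol ether (which would also erase the controlling stereocentre), bonding at C4 in place of C10, and closure on the wrong arene face. A C10 epimer would have to be removed by chromatography before any contact with base, because epimerisation at C7 would turn it into the enantiomer of 19. The fallback makes the same C9–C10 bond and closes the same ring by a closed-shell alkylation of the free phenol, a known way to cyclohexa-2,5-dienones from phenolic diazoketones. It sets out from 16 and returns at 19.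
- Trifluoroacetylation of the kinetic enolate of 16 (LiN(SiMe3)2, CF3CO2CH2CF3, THF, −78 °C) would give the trifluoroacetyl ketone F1.
- Regitz-type diazo transfer with loss of the trifluoroacetyl group (MsN3, Et3N, H2O, MeCN) would give the silyl-protected diazoketone F2.
- Bu4NF buffered with AcOH would free the phenol to give the phenolic diazoketone F3.
- Brief exposure to CF3CO2H in CH2Cl2 at −20 °C would protonate the diazo carbon, and the para carbon C10 of the phenol would displace N2 to give the hydroxy dienone F4.
- Me3SiCl and imidazole would convert F4 into 19.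

Step 14. Two carbonyl groups compete for the metal and the proton donor. Enolisation of the C8 ketone toward C7 by amide or alkoxide would expel the β-silyloxy group, and incomplete or excessive reduction would blur the regiodefined enolate. The fallback takes the C8 ketone out by hydride before the dissolving-metal step, so that lithium has only the enone to reduce and the C8 hydroxyl serves as the single proton donor. It sets out from 20 and returns at 26.
- NaBH4 in MeOH/CH2Cl2 at −78 °C, which reduces a saturated ketone in preference to a conjugated one, would give the 8β-hydroxy enone F5.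
- Li in NH3/THF followed by Me3SiCl and Et3N would give the tris(silyl) enol ether F6.
- m-CPBA followed by dilute HCl would give the 8β-epimeric triol ketone F7.
- Dess–Martin oxidation would convert F7 into 26.

Step 9. The hindered imide may be opened at the ring carbonyl of the auxiliary, or the tertiary aluminium aldolate may undergo retro-aldol cleavage before the amide is transferred. The fallback removes the auxiliary by hydrolysis before the hydroxyl is installed. It sets out from 13 and returns at 16.
- LiOH and H2O2 in THF/H2O at 0 °C would give the unsaturated acid F8 and recovered 8.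
- MeLi (2.2 equiv, Et2O, 0 °C, inverse quench into cold aqueous NH4Cl) would add to the lithium carboxylate and give the β,γ-unsaturated methyl ketone F9, which is handled without base to keep C7 intact.
- Mukaiyama hydration (Co(acac)2, PhSiH3, O2) would convert F9 into 16.

Further compounds
F1 | step 12 | (5R)-5-({2,6-dimethyl-3-[tri(propan-2-yl)silyloxy]phenyl}methyl)-1,1,1-trifluoro-6-hydroxy-6-methylheptane-2,4-dione | CC(C)(O)[C@@H](Cc1c(C)ccc(O[Si](C(C)C)(C(C)C)C(C)C)c1C)C(=O)CC(=O)C(F)(F)F
F2 | step 12 | (3R)-1-diazo-3-({2,6-dimethyl-3-[tri(propan-2-yl)silyloxy]phenyl}methyl)-4-hydroxy-4-methylpentan-2-one | CC(C)(O)[C@@H](Cc1c(C)ccc(O[Si](C(C)C)(C(C)C)C(C)C)c1C)C(=O)C=[N+]=[N-]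
F3 | step 12 | (3R)-1-diazo-4-hydroxy-3-[(3-hydroxy-2,6-dimethylphenyl)methyl]-4-methylpentan-2-one | CC(C)(O)[C@@H](Cc1c(C)ccc(O)c1C)C(=O)C=[N+]=[N-]
F4 | step 12 | (7R,10S)-11-hydroxyeudesma-1,4-diene-3,8-dione | O=C1C=C[C@]2(C)CC(=O)[C@@H](C(C)(C)O)CC2=C1C
F5 | step 14 | 8β-hydroxy-11-(trimethylsilyloxy)eudesm-4-en-3-one | O=C1CC[C@]2(C)C[C@@H](O)[C@@H](C(C)(C)O[Si](C)(C)C)CC2=C1C
F6 | step 14 | 3,8β,11-tris(trimethylsilyloxy)-5αH-eudesm-3-ene | C[Si](C)(C)OC=1CC[C@]2(C)C[C@@H](O[Si](C)(C)C)[C@@H](C(C)(C)O[Si](C)(C)C)C[C@H]2C=1C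
F7 | step 14 | 4α,8β,11-trihydroxy-5αH-eudesman-3-one | O=C1CC[C@]2(C)C[C@@H](O)[C@@H](C(C)(C)O)C[C@H]2[C@]1(C)O
F8 | step 9 | (2R)-2-({2,6-dimethyl-3-[tri(propan-2-yl)silyloxy]phenyl}methyl)-3-methylbut-3-enoic acid | C=C(C)[C@@H](Cc1c(C)ccc(O[Si](C(C)C)(C(C)C)C(C)C)c1C)C(=O)O
F9 | step 9 | (3R)-3-({2,6-dimethyl-3-[tri(propan-2-yl)silyloxy]phenyl}methyl)-4-methylpent-4-en-2-one | C=C(C)[C@@H](Cc1c(C)ccc(O[Si](C(C)C)(C(C)C)C(C)C)c1C)C(C)=O
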